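**Retrosynthetic overview**
- The target comes from its aryl triisopropylsilyl (TIPS) ether by fluoride desilylation; this is the only protecting group in the route.
- Key C7–C8 bond: hexanal is used directly as an acyl-anion equivalent (nucleophilic acyl radical) and adds anti-Markovnikov to the terminal alkene of the fully assembled (R)-acetate, so no dithiane is put on or taken off.
- Ar–C1 bond and acetate: the aryl Grignard from TIPS-protected 3-bromo-5-methoxyphenol opens (R)-1,2-epoxyhept-6-ene at CH2, and the alkoxide is quenched with Ac2O in the same pot.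
- The (R)-epoxide comes from (R)-epichlorohydrin and 3-butenylmagnesium bromide; the chiral pool sets C2 and its C–O bond is never broken.
- Rings: none is built. The arene is bought; the only ring closed is the oxirane in step 2, reopened in step 3.

Assumption: the target is (R) at C2 (read from the SMILES), and 3-bromo-5-methoxyphenol, (R)-epichlorohydrin, 3-butenylmagnesium bromide (0.5 M in THF) and hexanal are catalogue items.

**Step 1**
Reactants: 1 3-bromo-5-methoxyphenol
Product: 2 (3-bromo-5-methoxyphenoxy)triisopropylsilane
Conditions: TIPSCl (1.1 equiv), imidazole (2 equiv), DMF, rt, 3 h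
Reagents that add atoms: triisopropylsilyl chloride, CC(C)[Si](Cl)(C(C)C)C(C)C
Why: Imidazole-promoted O-silylation (silyl ether formation) masks the acidic phenol so the aryl Grignard can be made; the bulky aryl TIPS ether tolerates Mg, alkoxides, Ac2O and radical conditions and is later removed by fluoride without touching the alkyl acetate.

**Step 2**
Reactants: 3 (R)-epichlorohydrin; 4 but-3-en-1-ylmagnesium bromide
Product: 7 (R)-2-(pent-4-en-1-yl)oxirane, via bromomagnesium chloroalkoxide 5 (not isolated), via chlorohydrin 6 (not isolated)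
Conditions: CuI (5 mol%), THF, −40 → −10 °C; aq. work-up (crude 6); powdered NaOH (2 equiv), Et2O, rt, 3 h; distil
Reagents that add atoms: none
Why: Cu-catalysed Grignard ring-opening of the epoxide at its unhindered CH2 (faster than SN2 at C–Cl under Cu(I) at low temperature), then base-induced intramolecular Williamson ring closure; no bond to the stereocentre is broken, so the (R)-centre of 3 is carried unchanged into 7.

**Step 3**
Reactants: 2 (3-bromo-5-methoxyphenoxy)triisopropylsilane; 7 (R)-2-(pent-4-en-1-yl)oxirane
Product: 10 (R)-1-[3-methoxy-5-(triisopropylsilyloxy)phenyl]hept-6-en-2-yl acetate, via aryl Grignard 8 (not isolated), via bromomagnesium alkoxide 9 (not isolated)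
Conditions: Mg (1.3 equiv), I2 (cat.), THF, 50 °C; decant from Mg; CuI (10 mol%), 7 (1.1 equiv), −30 → 0 °C; then Ac2O (2.5 equiv), DMAP (10 mol%), 0 °C → rt
Reagents that add atoms: magnesium, [Mg] (stays only in intermediates 8 and 9); acetic anhydride, CC(=O)OC(C)=O
Why: Grignard formation, Cu-catalysed SN2 opening of the terminal epoxide at CH2 and in-situ DMAP-catalysed O-acylation of the magnesium alkoxide; the C2–O bond of 7 is never broken, so the acetate is (R) as in the target.

**Step 4**
Reactants: 10 (R)-1-[3-methoxy-5-(triisopropylsilyloxy)phenyl]hept-6-en-2-yl acetate; 11 hexanal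
Product: 12 (R)-1-[3-methoxy-5-(triisopropylsilyloxy)phenyl]-8-oxotridecan-2-yl acetate
Conditions: 11 (8 equiv), N-hydroxyphthalimide (15 mol%), (BzO)2 (10 mol%, two portions), degassed PhMe, 80 °C, Ar, 16 h
Reagents that add atoms: none
Why: Radical-chain hydroacylation under polarity-reversal catalysis: the electrophilic phthalimide-N-oxyl abstracts the hydridic formyl H of hexanal, the nucleophilic acyl radical adds to the terminal CH2 of the alkene, and the secondary adduct radical takes H back from NHPI or the excess aldehyde; this is an addition with no co-product, and the high aldehyde concentration keeps a 1,5-H shift from C2–H (which would erode ee) minor.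

**Step 5**
Reactants: 12 (R)-1-[3-methoxy-5-(triisopropylsilyloxy)phenyl]-8-oxotridecan-2-yl acetate
Product: 13 (R)-1-(3-hydroxy-5-methoxyphenyl)-8-oxotridecan-2-yl acetate
Conditions: TBAF (1.2 equiv), AcOH (1.5 equiv), THF, 0 °C, 30 min
Reagents that add atoms: none
Why: Fluoride-induced desilylation of the aryl silyl ether (driven by the strong Si–F bond); the AcOH buffer protonates the phenoxide at once, so the secondary acetate and the enolisable ketone survive and the stereocentre is not involved.

**Compound list**
1 | 3-bromo-5-methoxyphenol | COc1cc(O)cc(Br)c1 | starting material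
2 | (3-bromo-5-methoxyphenoxy)triisopropylsilane | COc1cc(Br)cc(O[Si](C(C)C)(C(C)C)C(C)C)c1 | intermediate
3 | (R)-epichlorohydrin [(R)-2-(chloromethyl)oxirane] | ClC[C@H]1CO1 | starting material
4 | but-3-en-1-ylmagnesium bromide | C=CCC[Mg]Br | starting material
5 | bromomagnesium (R)-1-chlorohept-6-en-2-olate | ClC[C@H](O[Mg]Br)CCCC=C | intermediate
6 | (R)-1-chlorohept-6-en-2-ol | ClC[C@H](O)CCCC=C | intermediate
7 | (R)-2-(pent-4-en-1-yl)oxirane | C=CCCC[C@@H]1CO1 | intermediate
8 | [3-methoxy-5-(triisopropylsilyloxy)phenyl]magnesium bromide | COc1cc([Mg]Br)cc(O[Si](C(C)C)(C(C)C)C(C)C)c1 | intermediate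
9 | bromomagnesium (R)-1-[3-methoxy-5-(triisopropylsilyloxy)phenyl]hept-6-en-2-olate | C=CCCC[C@H](Cc1cc(O[Si](C(C)C)(C(C)C)C(C)C)cc(OC)c1)O[Mg]Br | intermediate
10 | (R)-1-[3-methoxy-5-(triisopropylsilyloxy)phenyl]hept-6-en-2-yl acetate | C=CCCC[C@H](Cc1cc(O[Si](C(C)C)(C(C)C)C(C)C)cc(OC)c1)OC(C)=O | intermediate
11 | hexanal | CCCCCC=O | starting material
12 | (R)-1-[3-methoxy-5-(triisopropylsilyloxy)phenyl]-8-oxotridecan-2-yl acetate | CCCCCC(=O)CCCCC[C@H](Cc1cc(O[Si](C(C)C)(C(C)C)C(C)C)cc(OC)c1)OC(C)=O | intermediate
13 | (R)-1-(3-hydroxy-5-methoxyphenyl)-8-oxotridecan-2-yl acetate (CNP0302149.1) | CCCCCC(=O)CCCCC[C@H](Cc1cc(O)cc(OC)c1)OC(C)=O | target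

**Totals**
Total steps: 5. Longest linear sequence: 4 (steps 1, 3, 4, 5 from compound 1; equally steps 2, 3, 4, 5 from compounds 3 and 4).

**Three steps most likely to fail, with fallbacks**

Step 4 (key hydroacylation). The risks are a short radical chain with an unactivated alkene, decarbonylation of the acyl radical, hydrogen abstraction at ArCH2, and partial loss of ee through a 1,5-H shift from C2–H; ee should be checked by chiral HPLC on 12. The fallback sets out from 10 and comes back at 12. Anti-Markovnikov radical addition of HBr (HBr, cat. (BzO)2, hexane, 0 °C) to the alkene of 10 gives (R)-7-bromo-1-[3-methoxy-5-(triisopropylsilyloxy)phenyl]heptan-2-yl acetate F1. F1 is then acylated with hexanal 11 under Ni/photoredox/hydrogen-atom-transfer catalysis (Ir photocatalyst, NiBr2·dtbbpy, quinuclidine, K2CO3, dioxane, blue LED, rt). The aldehyde-derived acyl radical is captured by nickel and joined to the C–Br carbon, giving 12; the radical now sits at C7, where hydrogen transfer from C2–H is disfavoured.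

Step 3 (one-pot Grignard opening and acetylation). The risks are bromohydrin formation from MgBr2, incomplete acylation of the magnesium alkoxide, and aryl ketone by-products if Grignard reagent remains. The fallback sets out from 2 and 7 and comes back at 10. Br/Li exchange on 2 (n-BuLi, THF, −78 °C) gives [3-methoxy-5-(triisopropylsilyloxy)phenyl]lithium F2. F2 opens 7 under BF3·OEt2 activation at −78 °C (no copper, no magnesium halide) and after work-up the isolated alcohol (R)-1-[3-methoxy-5-(triisopropylsilyloxy)phenyl]hept-6-en-2-ol F3 is obtained. Separate acetylation of F3 (Ac2O, pyridine, DMAP, CH2Cl2, rt) gives 10.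

Step 2 (volatile epoxide from epichlorohydrin). The risks are partial attack at C–Cl, which erodes ee, and loss of the volatile 7 on isolation. The fallback reverses the order in which the two carbon groups are attached; it sets out from 8 (made from 2 as in step 3) and 4 and comes back at 10 without passing through 7. Grignard 8 with CuI opens purchased (S)-epichlorohydrin (ClC[C@@H]1CO1) to (S)-1-chloro-3-[3-methoxy-5-(triisopropylsilyloxy)phenyl]propan-2-ol F4. NaH in THF at 0 °C closes F4 to the non-volatile (S)-2-[3-methoxy-5-(triisopropylsilyloxy)benzyl]oxirane F5. F5 is opened at its CH2 by 4 with CuI to give alkoxide 9, which is quenched with Ac2O/DMAP to give 10. The (S)-reagent is needed here because the former CH2Cl carbon now becomes the chain side.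

**Further compounds**
F1 | step 4 | (R)-7-bromo-1-[3-methoxy-5-(triisopropylsilyloxy)phenyl]heptan-2-yl acetate | BrCCCCC[C@H](Cc1cc(O[Si](C(C)C)(C(C)C)C(C)C)cc(OC)c1)OC(C)=O
F2 | step 3 | [3-methoxy-5-(triisopropylsilyloxy)phenyl]lithium | [Li]c1cc(OC)cc(O[Si](C(C)C)(C(C)C)C(C)C)c1
F3 | step 3 | (R)-1-[3-methoxy-5-(triisopropylsilyloxy)phenyl]hept-6-en-2-ol | C=CCCC[C@H](Cc1cc(O[Si](C(C)C)(C(C)C)C(C)C)cc(OC)c1)O
F4 | step 2 | (S)-1-chloro-3-[3-methoxy-5-(triisopropylsilyloxy)phenyl]propan-2-ol | COc1cc(C[C@H](O)CCl)cc(O[Si](C(C)C)(C(C)C)C(C)C)c1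
F5 | step 2 | (S)-2-[3-methoxy-5-(triisopropylsilyloxy)benzyl]oxirane | COc1cc(C[C@H]2CO2)cc(O[Si](C(C)C)(C(C)C)C(C)C)c1
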